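## Retrosynthetic overview

1. Endgame: the C6 phenol, the side-chain acetate and the C3 angelate of the cis-(2R,3R) dihydrobenzofuran go back to a PMB ether, a TBS ether and a trans-(2R,3S) 3-ol. C3 of that alcohol is inverted in the esterification.
2. Pivotal feature: four of the five atoms of the dihydrofuran ring (O1, C7a, C3a, C3) are the phenol oxygen, two ring carbons and the formyl carbon of a salicylaldehyde. The fifth atom, C2, carries only H and the CH2=C(CH2OR) branch, so it is cut out as a one-carbon unit that acts first as a nucleophile (towards C3) and then as an electrophile (towards O1).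
3. Key disconnection, C2–C3 and O1–C2, a formal (4+1) annulation: 5-acetyl-2-hydroxy-4-(PMB-oxy)benzaldehyde plus the allylide of a 2-(silyloxymethyl)allyl (2R,5R)-2,5-dimethylthiolanium salt.
4. Ring order: the benzene ring is bought, and the thiolane ring of the chiral carrier is made separately and released again. A transient oxirane follows, and the dihydrofuran ring is the only ring of the target that is built, in the key step.
5. Fragments: the aldehyde comes from 5-bromo-2,4-dihydroxybenzaldehyde (O4-selective PMB ether, Stille acetylation). The salt comes from 2-methylenepropane-1,3-diol and (2S,5S)-hexane-2,5-diol.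

Key step: step 8

Assumption: the (2R,5R)-thiolane is taken to induce the same sense as in epoxidations of aromatic aldehydes with its benzyl and 2-substituted allyl salts, that is (S,S)-trans oxiranes; if the annulation ran in the opposite sense, the same sequence would start from (2R,5R)-hexane-2,5-diol.

## Route

Step 1
Reactants: 1 5-bromo-2,4-dihydroxybenzaldehyde
Product: 2 5-bromo-2-hydroxy-4-[(4-methoxybenzyl)oxy]benzaldehyde
Conditions: PMBCl (1.05 equiv), NaHCO3, MeCN, 70 °C
Reagents that add atoms: 4-methoxybenzyl chloride (PMBCl), COc1ccc(CCl)cc1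
Why: Williamson etherification under weak-base control, in which the free and more acidic C4 hydroxyl (para to CHO, ortho to Br) should be alkylated while the C2 hydroxyl stays locked in its hydrogen bond to the aldehyde.

Step 2
Reactants: 2 5-bromo-2-hydroxy-4-[(4-methoxybenzyl)oxy]benzaldehyde
Product: 4 5-acetyl-2-hydroxy-4-[(4-methoxybenzyl)oxy]benzaldehyde, via ethyl enol ether 3 (not isolated)
Conditions: Bu3Sn[C(OEt)=CH2] (1.3 equiv), PdCl2(PPh3)2 (5 mol %), toluene, 100 °C; then 1 M HCl, THF, rt
Reagents that add atoms: tributyl(1-ethoxyvinyl)stannane, CCCC[Sn](CCCC)(CCCC)C(=C)OCC; water, O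
Why: Migita–Kosugi–Stille coupling of the aryl bromide with an acetyl anion equivalent at zerovalent palladium, neutral and anhydrous so that the chelated phenol and the aldehyde are tolerated, followed by enol ether hydrolysis in dilute acid that should leave the aryl PMB ether intact.

Step 3
Reactants: 5 (2S,5S)-hexane-2,5-diol
Product: 6 (2S,5S)-hexane-2,5-diyl dimethanesulfonate
Conditions: MsCl (2.4 equiv), Et3N (3 equiv), CH2Cl2, −20 to 0 °C
Reagents that add atoms: methanesulfonyl chloride (MsCl), CS(=O)(=O)Cl
Why: Sulfonate ester formation takes place at oxygen only, so both C–O bonds and both (S) centres remain untouched.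

Step 4
Reactants: 6 (2S,5S)-hexane-2,5-diyl dimethanesulfonate
Product: 7 (2R,5R)-2,5-dimethylthiolane
Conditions: Na2S·9H2O, EtOH, rt
Reagents that add atoms: sodium sulfide (Na2S, used as the nonahydrate), [Na+].[Na+].[S-2]
Why: Double SN2 displacement by sulfide, the second one a 5-exo-tet ring closure, inverts both carbinol carbons and should turn the (S,S) dimesylate into the C2-symmetric (R,R) thiolane.

Step 5
Reactants: 8 2-methylenepropane-1,3-diol
Product: 9 2-{[(tert-butyldimethylsilyl)oxy]methyl}prop-2-en-1-ol
Conditions: NaH (1.0 equiv), THF, 0 °C to rt; then TBSCl (1.0 equiv)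
Reagents that add atoms: tert-butyldimethylsilyl chloride (TBSCl), CC(C)(C)[Si](C)(C)Cl
Why: Monosilylation of a symmetrical diol through its sparingly soluble monosodium alkoxide, which reacts with the silyl chloride faster than the neutral hydroxyl of the product does.

Step 6
Reactants: 9 2-{[(tert-butyldimethylsilyl)oxy]methyl}prop-2-en-1-ol
Product: 10 {[2-(bromomethyl)prop-2-en-1-yl]oxy}(tert-butyl)dimethylsilane
Conditions: CBr4, PPh3, CH2Cl2, 0 °C
Reagents that add atoms: tetrabromomethane (CBr4), BrC(Br)(Br)Br
Why: Appel reaction at a primary allylic carbon under nearly neutral conditions that spare the silyl ether, and allylic transposition is degenerate in this 2-substituted allyl system.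

Step 7
Reactants: 7 (2R,5R)-2,5-dimethylthiolane; 10 {[2-(bromomethyl)prop-2-en-1-yl]oxy}(tert-butyl)dimethylsilane
Product: 11 (2R,5R)-1-(2-{[(tert-butyldimethylsilyl)oxy]methyl}allyl)-2,5-dimethylthiolan-1-ium tetrafluoroborate
Conditions: AgBF4 (1.0 equiv), CH2Cl2, 0 °C to rt, dark
Reagents that add atoms: AgBF4 (silver tetrafluoroborate), [Ag+].F[B-](F)(F)F
Why: S-alkylation of the sulfide is made irreversible by precipitation of AgBr, and because the two lone pairs of the C2-symmetric sulfide are homotopic only one sulfonium salt can form and sulfur is not a stereocentre.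

Step 8
Reactants: 4 5-acetyl-2-hydroxy-4-[(4-methoxybenzyl)oxy]benzaldehyde; 11 (2R,5R)-1-(2-{[(tert-butyldimethylsilyl)oxy]methyl}allyl)-2,5-dimethylthiolan-1-ium tetrafluoroborate
Product: 15 trans alcohol 1-{(2R,3S)-2-(3-{[tert-butyldimethylsilyl]oxy}prop-1-en-2-yl)-3-hydroxy-6-[(4-methoxybenzyl)oxy]-2,3-dihydrobenzofuran-5-yl}ethanone, via sulfonium allylide 12 (not isolated), via anti betaine 13 (not isolated), via trans vinyl epoxide 14 (not isolated)
Conditions: 11 (1.3 equiv), Cs2CO3 (2.5 equiv), MeCN, −20 °C to rt
Reagents that add atoms: none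
Why: Cs2CO3 turns 4 into its phenoxide and reversibly deprotonates 11 to allylide 12, whose α-carbon adds to the formyl group (C2–C3 bond) to give anti betaine 13, and the alkoxide of 13 expels the thiolane by 3-exo-tet closure to trans vinyl epoxide 14. The ortho phenoxide then attacks the allylic epoxide carbon C2 from the rear of its C–O bond (O1–C2 bond), a 5-endo-tet epoxide opening that closes the dihydrofuran ring and is eased by allylic loosening of that bond, whereas attack at benzylic C3 would need a four-membered ring and SN2′ attack at the terminal CH2 a seven-membered one. The closest known reactions are the sulfur ylide annulation of salicylaldehydes to 2,3-dihydrobenzofuran-3-ols, which passes through the same kind of 2-(oxiranyl)phenoxide, and the asymmetric Corey–Chaykovsky synthesis of vinyl oxiranes from aromatic aldehydes and 2-substituted allyl salts of 2,5-dimethylthiolane. C3 is set in the addition, because one ring methyl group of the thiolane shields one face of the preferred ylide conformer and the aldehyde meets the open face, which for the (2R,5R) sulfide should give the (S) carbinol carbon. C2 follows from the anti betaine preference, which gives the trans oxirane with (S) at C2, and from the single inversion in the opening, so that 15 should be the (2R,3S) trans alcohol. The step needs aldehyde over ketone selectivity, secured by the flanking OPMB group and the para phenoxide that deactivate the acetyl group, and C–C bond formation over O-allylation of the phenoxide by 11, secured by delocalisation of that phenoxide into both carbonyl groups and by the low temperature, while a [2,3] shift is held back because the only other α-hydrogens on sulfur sit on tertiary ring carbons.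

Step 9
Reactants: 15 trans alcohol (2R,3S); 16 angelic acid [(Z)-2-methylbut-2-enoic acid]
Product: 17 cis angelate (2R,3R)-5-acetyl-2-(3-{[tert-butyldimethylsilyl]oxy}prop-1-en-2-yl)-6-[(4-methoxybenzyl)oxy]-2,3-dihydrobenzofuran-3-yl (Z)-2-methylbut-2-enoate
Conditions: 16 (2 equiv), PPh3 (2 equiv), DIAD (2 equiv), toluene, 0 °C to rt
Reagents that add atoms: none
Why: Mitsunobu esterification, in which angelate displaces the C3 oxyphosphonium group by SN2 with inversion (3S to 3R, trans to cis), the acid serves only as a carboxylate nucleophile so that the Z alkene should not drift to the tiglate, the non-polar solvent disfavours ionisation, and anti elimination is not available because C2–H lies syn to the leaving group.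

Step 10
Reactants: 17 cis angelate silyl ether
Product: 18 (2R,3R)-5-acetyl-2-(3-hydroxyprop-1-en-2-yl)-6-[(4-methoxybenzyl)oxy]-2,3-dihydrobenzofuran-3-yl (Z)-2-methylbut-2-enoate
Conditions: HF·pyridine, pyridine, THF, 0 °C to rt
Reagents that add atoms: none
Why: Fluoride-mediated silyl ether cleavage in a buffered, weakly acidic medium, chosen because in the cis ester C2–H is anti to the angelate and a basic fluoride source could trigger elimination to the benzofuran or acyl migration.

Step 11
Reactants: 18 primary allylic alcohol
Product: 19 (2R,3R)-5-acetyl-2-[3-(acetyloxy)prop-1-en-2-yl]-6-[(4-methoxybenzyl)oxy]-2,3-dihydrobenzofuran-3-yl (Z)-2-methylbut-2-enoate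
Conditions: Ac2O, pyridine, CH2Cl2, 0 °C to rt
Reagents that add atoms: acetic anhydride, CC(=O)OC(C)=O
Why: Pyridine-mediated O-acylation of the only free hydroxyl, run without a stronger nucleophilic catalyst so that neither the angelate geometry nor the C3 ester is put at risk.

Step 12
Reactants: 19 PMB-protected target
Product: 20 target (2R,3R)-5-acetyl-2-[3-(acetyloxy)prop-1-en-2-yl]-6-hydroxy-2,3-dihydrobenzofuran-3-yl (Z)-2-methylbut-2-enoate
Conditions: DDQ (1.5 equiv), CH2Cl2/aqueous pH 7 phosphate buffer, 0 °C to rt
Reagents that add atoms: none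
Why: Oxidative PMB ether cleavage, in which DDQ removes hydride from the 4-methoxybenzylic CH2, water traps the cation and the hemiacetal collapses to the phenol, all under neutral conditions that should spare both esters, both alkenes and the ionisable C3–O bond.

## Compound list

1 | 5-bromo-2,4-dihydroxybenzaldehyde | O=Cc1cc(Br)c(O)cc1O | starting material
2 | 5-bromo-2-hydroxy-4-[(4-methoxybenzyl)oxy]benzaldehyde | O=Cc1cc(Br)c(OCc2ccc(OC)cc2)cc1O | intermediate
3 | 5-(1-ethoxyvinyl)-2-hydroxy-4-[(4-methoxybenzyl)oxy]benzaldehyde | C=C(OCC)c1cc(C=O)c(O)cc1OCc2ccc(OC)cc2 | intermediate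
4 | 5-acetyl-2-hydroxy-4-[(4-methoxybenzyl)oxy]benzaldehyde | O=Cc1cc(C(C)=O)c(OCc2ccc(OC)cc2)cc1O | intermediate
5 | (2S,5S)-hexane-2,5-diol | C[C@H](O)CC[C@H](C)O | starting material
6 | (2S,5S)-hexane-2,5-diyl dimethanesulfonate | C[C@H](OS(C)(=O)=O)CC[C@H](C)OS(C)(=O)=O | intermediate
7 | (2R,5R)-2,5-dimethylthiolane | S1[C@H](C)CC[C@H]1C | intermediate
8 | 2-methylenepropane-1,3-diol | C=C(CO)CO | starting material
9 | 2-{[(tert-butyldimethylsilyl)oxy]methyl}prop-2-en-1-ol | C=C(CO)CO[Si](C)(C)C(C)(C)C | intermediate
10 | {[2-(bromomethyl)prop-2-en-1-yl]oxy}(tert-butyl)dimethylsilane | C=C(CBr)CO[Si](C)(C)C(C)(C)C | intermediate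
11 | (2R,5R)-1-(2-{[(tert-butyldimethylsilyl)oxy]methyl}allyl)-2,5-dimethylthiolan-1-ium tetrafluoroborate | C=C(CO[Si](C)(C)C(C)(C)C)C[S+]1[C@H](C)CC[C@H]1C.F[B-](F)(F)F | intermediate
12 | sulfonium allylide derived from 11 | C=C(CO[Si](C)(C)C(C)(C)C)[CH-][S+]1[C@H](C)CC[C@H]1C | intermediate
13 | anti betaine, (S) at the carbinolate carbon (future C3) and (R) at the sulfonium-bearing carbon (future C2), drawn with the phenol protonated | C=C(CO[Si](C)(C)C(C)(C)C)[C@@H]([S+]1[C@H](C)CC[C@H]1C)[C@@H]([O-])c2cc(C(C)=O)c(OCc3ccc(OC)cc3)cc2O | intermediate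
14 | trans vinyl epoxide 1-{5-[(2S,3S)-3-(3-{[tert-butyldimethylsilyl]oxy}prop-1-en-2-yl)oxiran-2-yl]-4-hydroxy-2-[(4-methoxybenzyl)oxy]phenyl}ethanone, present as its cesium phenoxide | C=C(CO[Si](C)(C)C(C)(C)C)[C@@H]1O[C@H]1c2cc(C(C)=O)c(OCc3ccc(OC)cc3)cc2O | intermediate
15 | trans alcohol 1-{(2R,3S)-2-(3-{[tert-butyldimethylsilyl]oxy}prop-1-en-2-yl)-3-hydroxy-6-[(4-methoxybenzyl)oxy]-2,3-dihydrobenzofuran-5-yl}ethanone | C=C(CO[Si](C)(C)C(C)(C)C)[C@H]1Oc2cc(OCc3ccc(OC)cc3)c(C(C)=O)cc2[C@@H]1O | intermediate
16 | angelic acid, (Z)-2-methylbut-2-enoic acid | C/C=C(/C)C(=O)O | starting material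
17 | cis angelate (2R,3R), TBS and PMB protected | C=C(CO[Si](C)(C)C(C)(C)C)[C@H]1Oc2cc(OCc3ccc(OC)cc3)c(C(C)=O)cc2[C@H]1OC(=O)/C(C)=C\C | intermediate
18 | cis angelate (2R,3R) with free primary allylic alcohol, PMB protected | C=C(CO)[C@H]1Oc2cc(OCc3ccc(OC)cc3)c(C(C)=O)cc2[C@H]1OC(=O)/C(C)=C\C | intermediate
19 | cis angelate (2R,3R) with side-chain acetate, PMB protected | C=C(COC(C)=O)[C@H]1Oc2cc(OCc3ccc(OC)cc3)c(C(C)=O)cc2[C@H]1OC(=O)/C(C)=C\C | intermediate
20 | (2R,3R)-5-acetyl-2-[3-(acetyloxy)prop-1-en-2-yl]-6-hydroxy-2,3-dihydrobenzofuran-3-yl (Z)-2-methylbut-2-enoate | C=C(COC(C)=O)[C@H]1Oc2cc(O)c(C(C)=O)cc2[C@H]1OC(=O)/C(C)=C\C | target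

## Step count and risks

Total step count: 12.

Longest linear sequence: 8 steps (5 → 6 → 7 → 11 → 15 → 17 → 18 → 19 → 20). The branch from 8 has the same length, and the branch from 1 has 7 steps.

**Step 8.**
- Risk: The formyl group of the phenoxide is a weak electrophile. Competing processes are alkylation of the phenoxide oxygen by the allylic salt, decay of the ylide, and direct displacement of the thiolane from the betaine by the phenoxide, which would reverse the relative configuration. Reversible betaine formation may also erode the facial selectivity.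
- Fallback: it sets out from 4 and separates C–C bond formation from ring closure.
  - The phenol is silylated (TBSCl, imidazole, DMF) to 5-acetyl-2-[(tert-butyldimethylsilyl)oxy]-4-[(4-methoxybenzyl)oxy]benzaldehyde F1, a normal and more electrophilic aromatic aldehyde.
  - Ylide 12, preformed from 11 with KHMDS in THF at −78 °C, is added to it, and the O-silylated (2S,3S)-trans vinyl epoxide F2 is isolated.
  - Cs2CO3 in DMF/water cleaves the aryl silyl ether selectively beside the alkyl one. The liberated phenoxide 14 cyclises, and the route is rejoined at 15.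

**Step 9.**
- Risk: The carboxylate must approach C3 on the face that carries the C2 substituent. Slow substitution may therefore give way to ionisation of the doubly oxygen-activated benzylic oxyphosphonium ion, with loss of configuration at C3 or aromatisation by loss of the C3 oxygen.
- Fallback: it sets out from 15 and separates the inversion from the introduction of the angelate.
  - A Mitsunobu reaction with the more acidic 4-nitrobenzoic acid (PPh3, DIAD, toluene) gives the cis (2R,3R) 4-nitrobenzoate F3.
  - Methanolysis (K2CO3, MeOH, 0 °C) gives the cis (2R,3R) alcohol F4.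
  - F4 is acylated with retention by angelic 2,4,6-trichlorobenzoic anhydride F5, made from 16 with 2,4,6-trichlorobenzoyl chloride and Et3N in toluene (Yamaguchi-type esterification). The route is rejoined at 17.

**Step 12.**
- Risk: Hydride abstraction from an aryl PMB ether whose oxygen is conjugated with the acetyl group may be slow. Oxidation at C2–H or loss of the C3 ester may then compete on the most precious intermediate.
- Fallback: it sets out from 15, unmasks the phenol early and then uses its hydrogen bond to the acetyl group as internal protection.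
  - Chelation-assisted cleavage (MgBr2·OEt2, Me2S, CH2Cl2, rt) gives the (2R,3S) trans alcohol with free C6 phenol F6.
  - A Mitsunobu reaction with 16 gives the cis (2R,3R) angelate with free C6 phenol F7. The chelated phenol is a poor competitor for the far more acidic carboxylic acid.
  - HF·pyridine gives the cis angelate with free phenol and free primary alcohol F8.
  - Ac2O (1 equiv) and pyridine at −20 to 0 °C acetylate the primary hydroxyl selectively. The route is rejoined at 20.

## Further compounds

F1 | step 8 | 5-acetyl-2-[(tert-butyldimethylsilyl)oxy]-4-[(4-methoxybenzyl)oxy]benzaldehyde | O=Cc1cc(C(C)=O)c(OCc2ccc(OC)cc2)cc1O[Si](C)(C)C(C)(C)C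
F2 | step 8 | O-silylated (2S,3S)-trans vinyl epoxide | C=C(CO[Si](C)(C)C(C)(C)C)[C@@H]1O[C@H]1c2cc(C(C)=O)c(OCc3ccc(OC)cc3)cc2O[Si](C)(C)C(C)(C)C
F3 | step 9 | cis (2R,3R) 4-nitrobenzoate | C=C(CO[Si](C)(C)C(C)(C)C)[C@H]1Oc2cc(OCc3ccc(OC)cc3)c(C(C)=O)cc2[C@H]1OC(=O)c4ccc(cc4)[N+](=O)[O-]
F4 | step 9 | cis (2R,3R) alcohol | C=C(CO[Si](C)(C)C(C)(C)C)[C@H]1Oc2cc(OCc3ccc(OC)cc3)c(C(C)=O)cc2[C@H]1O
F5 | step 9 | angelic 2,4,6-trichlorobenzoic anhydride | C/C=C(/C)C(=O)OC(=O)c1c(Cl)cc(Cl)cc1Cl
F6 | step 12 | (2R,3S) trans alcohol with free C6 phenol | C=C(CO[Si](C)(C)C(C)(C)C)[C@H]1Oc2cc(O)c(C(C)=O)cc2[C@@H]1O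
F7 | step 12 | cis (2R,3R) angelate with free C6 phenol | C=C(CO[Si](C)(C)C(C)(C)C)[C@H]1Oc2cc(O)c(C(C)=O)cc2[C@H]1OC(=O)/C(C)=C\C
F8 | step 12 | cis angelate with free phenol and free primary alcohol | C=C(CO)[C@H]1Oc2cc(O)c(C(C)=O)cc2[C@H]1OC(=O)/C(C)=C\C
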